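Labdane numbering is used for all atoms: C1–C10 decalin, C11–C16 side chain, C17 on C8, C18/C19 on C4, C20 on C10.

**Retrosynthetic overview**
1. Feature: in ring A (C1–C5, C10) the methyl-bearing quaternary carbon C10 lies para, and C4 ortho, to the C3 oxygen. Ring A is therefore a masked 2,4-dimethylphenol whose meta carbon C5 carries C6–C7.
2. Key disconnection C9–C10: the phenol para carbon C10 is alkylated by a π-allylpalladium terminus C9 tethered from C5 through C6–C7–C8. Ring A is present first as the arene, and ring B closes in this dearomatization, which sets C9 and C10.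
3. The tether ends on the central allyl carbon C8, so both allyl termini close a six-membered ring, and an open CH2 terminus would win. The far terminus is therefore C13, tied back to C9 through C12–C11 as a 2-substituted cyclopentenyl carbonate, which makes the termini enantiotopic and gives one constitution.
4. Afterwards: C1=C2 hydrogenation, reductive methylation (C5 and the C4 gem-dimethyl), and C3 reduction. Ozonolysis of C8=C13 then opens the auxiliary ring to the C8 ketone and the C13 aldehyde, followed by C14 (Ohira–Bestmann), C17 (Wittig), C15 (carboxylation), C16 (cuprate, 13Z), hydroboration at C8 and oxidation to the axial aldehyde.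
5. The precursor comes from 2-bromo-1,3-dimethylbenzene and cyclopent-2-en-1-one by two Suzuki–Miyaura couplings.

Key step: step 11

Assumption: the sense of induction of the ligand on this new substrate class cannot be derived with certainty, so the first run settles which ligand enantiomer gives 15.
Remark: compounds 12–14 are racemates.

**Step 1**
Reactants: 1 2-bromo-1,3-dimethylbenzene
Product: 2 2-bromo-1,3-dimethyl-4-nitrobenzene
Conditions: fuming HNO3 (1.1 equiv), H2SO4/AcOH, 0 °C to rt
Reagents that add atoms: nitric acid, O[N+](=O)[O-]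
Why: Electrophilic aromatic nitration, in which the position ortho to one methyl group and para to the other should prevail over the position meta to both.

**Step 2**
Reactants: 2 2-bromo-1,3-dimethyl-4-nitrobenzene
Product: 3 3-bromo-2,4-dimethylaniline
Conditions: H2 (1 atm), sulfided Pt/C, EtOAc, rt
Reagents that add atoms: none
Why: Catalytic hydrogenation of a nitroarene over sulfided platinum, which is poisoned enough to leave the aryl bromide untouched.

**Step 3**
Reactants: 3 3-bromo-2,4-dimethylaniline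
Product: 5 3-bromo-2,4-dimethylphenol, via diazonium hydrogen sulfate 4 (not isolated)
Conditions: NaNO2, aq H2SO4, 0 °C; then into boiling aq H2SO4
Reagents that add atoms: water, O; sodium nitrite, [Na+].[O-]N=O (its nitrogen stays in 4 only)
Why: Diazotization and thermal hydrolysis of the diazonium salt (phenol synthesis by dediazoniation), to which the bromide and the methyl groups are inert.

**Step 4**
Reactants: 5 3-bromo-2,4-dimethylphenol
Product: 6 (3-bromo-2,4-dimethylphenoxy)tri(propan-2-yl)silane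
Conditions: TIPSCl, imidazole, DMF, rt
Reagents that add atoms: chlorotri(propan-2-yl)silane, CC(C)[Si](Cl)(C(C)C)C(C)C
Why: Silyl ether formation, with the bulky triisopropylsilyl group next to an ortho methyl group chosen to withstand the aqueous phosphate of the two cross-couplings.

**Step 5**
Reactants: 6 (3-bromo-2,4-dimethylphenoxy)tri(propan-2-yl)silane
Product: 7 (3-ethenyl-2,4-dimethylphenoxy)tri(propan-2-yl)silane
Conditions: vinyl-Bpin, Pd(OAc)2 (2 mol %), SPhos (4 mol %), K3PO4, toluene/H2O, 90 °C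
Reagents that add atoms: vinylboronic acid pinacol ester, C=CB1OC(C)(C)C(C)(C)O1
Why: Suzuki–Miyaura vinylation, for which a dialkylbiarylphosphine is the standard answer to a bromide flanked by two ortho methyl groups.

**Step 6**
Reactants: 8 cyclopent-2-en-1-one
Product: 9 2-iodocyclopent-2-en-1-one
Conditions: I2, pyridine/CH2Cl2, 0 °C to rt
Reagents that add atoms: iodine, II
Why: α-Iodination of an enone by conjugate addition of pyridine, iodination of the enolate and elimination (a Baylis–Hillman-type sequence).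

**Step 7**
Reactants: 7 (3-ethenyl-2,4-dimethylphenoxy)tri(propan-2-yl)silane; 9 2-iodocyclopent-2-en-1-one
Product: 11 2-{2-[2,6-dimethyl-3-(triisopropylsilyloxy)phenyl]ethyl}cyclopent-2-en-1-one, via B-alkyl-9-BBN 10 (not isolated)
Conditions: 9-BBN, THF, rt to 40 °C; then 9, PdCl2(dppf)·CH2Cl2 (5 mol %), AsPh3 (5 mol %), aq K3PO4, DMF, rt
Reagents that add atoms: 9-BBN, B1C2CCCC1CCC2 (stays in 10 only)
Why: Anti-Markovnikov hydroboration of the styrene followed by B-alkyl Suzuki–Miyaura coupling with the α-iodoenone, which runs at room temperature because the carbonyl group activates the C–I bond.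

**Step 8**
Reactants: 11 2-{2-[2,6-dimethyl-3-(triisopropylsilyloxy)phenyl]ethyl}cyclopent-2-en-1-one
Product: 12 (±)-2-{2-[2,6-dimethyl-3-(triisopropylsilyloxy)phenyl]ethyl}cyclopent-2-en-1-ol
Conditions: NaBH4, CeCl3·7H2O, MeOH, 0 °C
Reagents that add atoms: none
Why: Luche reduction adds hydride 1,2 to the enone and gives the allylic alcohol as a racemate, which is all the key step needs.

**Step 9**
Reactants: 12 (±)-2-{2-[2,6-dimethyl-3-(triisopropylsilyloxy)phenyl]ethyl}cyclopent-2-en-1-ol
Product: 13 (±)-2-{2-[2,6-dimethyl-3-(triisopropylsilyloxy)phenyl]ethyl}cyclopent-2-en-1-yl methyl carbonate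
Conditions: ClCO2Me, pyridine, DMAP (cat.), CH2Cl2, 0 °C
Reagents that add atoms: methyl chloroformate, COC(=O)Cl
Why: Acylation of the secondary allylic alcohol with a chloroformate under nucleophilic catalysis.

**Step 10**
Reactants: 13 (±)-2-{2-[2,6-dimethyl-3-(triisopropylsilyloxy)phenyl]ethyl}cyclopent-2-en-1-yl methyl carbonate
Product: 14 (±)-2-[2-(3-hydroxy-2,6-dimethylphenyl)ethyl]cyclopent-2-en-1-yl methyl carbonate
Conditions: TBAF (1.05 equiv), AcOH (1.1 equiv), THF, 0 °C
Reagents that add atoms: none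
Why: Fluoride cleavage of an aryl silyl ether, fast at 0 °C because phenoxide leaves silicon easily, and buffered with acetic acid so that the carbonate is not attacked.

**Step 11**
Reactants: 14 (±)-2-[2-(3-hydroxy-2,6-dimethylphenyl)ethyl]cyclopent-2-en-1-yl methyl carbonate
Product: 15 (9aS,9bR)-6,9a-dimethyl-1,2,4,5,9a,9b-hexahydro-7H-cyclopenta[a]naphthalen-7-one (9a = C10, 9b = C9; H9 anti to the C10 methyl group)
Conditions: Pd2(dba)3·CHCl3 (2.5 mol %), the appropriate enantiomer of DACH-phenyl bisphosphine [N,N'-trans-cyclohexane-1,2-diylbis(2-diphenylphosphinobenzamide)] (7.5 mol %), degassed CH2Cl2 (0.01 M), rt to 35 °C, no added base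
Reagents that add atoms: none
Why: Proposed new method: zerovalent palladium ionizes both enantiomers of 14 (loss of CO2 and methoxide, which deprotonates the phenol) to one and the same symmetric 2-substituted cyclopentenyl π-allyl complex C9–C8–C13, and the phenoxide attacks it through its para carbon C10 on the face away from the metal, giving a cross-conjugated dienone that cannot rearomatize because C10 keeps its methyl group. The closest known reactions are the palladium- and iridium-catalysed intramolecular allylic dearomatizations of para-tethered phenols to spirodienones and the asymmetric Tsuji–Trost alkylation of 2-substituted cycloalkenyl carbonates; a meta tether, a fused ring and a tether on the central allyl carbon have not been shown together. Ring B (C5, C6, C7, C8, C9, C10) closes as a six-membered ring, exo with respect to the departing metal, with C8 inside the ring and C8=C13 left behind in the cyclopentene. C9 is set by the C2-symmetric ligand, which makes the two enantiotopic termini unequal (the best understood mode of induction of this ligand class), and since either terminus gives the same skeleton, the terminus selectivity that an open-chain allyl with a CH2 end would lack becomes the enantioselection. C10 is set relative to C9 by the substrate: C11 is locked anti on the allyl and can only become equatorial on a chair-like ring B, which puts the C10 methyl group axial and anti to H9, whereas the epimer needs a boat. The step needs C10 over the ortho carbon C4 and over oxygen: C4 is flanked by the C3 oxygen and by C5 while C10 has C1–H as neighbour, the para product is the more stable dienone, O-closure would need an eight-membered meta-bridged ring, and high dilution holds back intermolecular O-allylation, which the catalyst can reverse.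

**Step 12**
Reactants: 15 (9aS,9bR)-6,9a-dimethyl-1,2,4,5,9a,9b-hexahydro-7H-cyclopenta[a]naphthalen-7-one
Product: 16 (9aS,9bR)-6,9a-dimethyl-1,2,4,5,8,9,9a,9b-octahydro-7H-cyclopenta[a]naphthalen-7-one
Conditions: H2 (1 atm), RhCl(PPh3)3 (10 mol %), toluene/EtOH, rt
Reagents that add atoms: none
Why: Homogeneous hydrogenation with RhCl(PPh3)3 saturates the disubstituted C1=C2 bond of a cross-conjugated dienone, as in steroidal 1,4-dien-3-ones, and leaves the tetrasubstituted C4=C5 and trisubstituted C8=C13 bonds alone.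

**Step 13**
Reactants: 16 (9aS,9bR)-6,9a-dimethyl-1,2,4,5,8,9,9a,9b-octahydro-7H-cyclopenta[a]naphthalen-7-one
Product: 18 (5aS,9aS,9bR)-6,6,9a-trimethyl-1,2,4,5,5a,6,8,9,9a,9b-decahydro-7H-cyclopenta[a]naphthalen-7-one, via lithium enolate 17 (not isolated)
Conditions: Li, t-BuOH (1.0 equiv), NH3(l)/THF, −78 to −33 °C; isoprene; MeI, −33 °C to rt
Reagents that add atoms: iodomethane, CI; lithium, [Li] (stays in 17 only)
Why: Dissolving-metal reductive alkylation of an enone, in which axial protonation at C5 sets H5 anti to the C10 methyl group (trans-decalin, 5S) and the regiodefined C3–C4 enolate is methylated at C4, the isolated C8=C13 bond being inert.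

**Step 14**
Reactants: 18 (5aS,9aS,9bR)-6,6,9a-trimethyl-1,2,4,5,5a,6,8,9,9a,9b-decahydro-7H-cyclopenta[a]naphthalen-7-one
Product: 19 (5aS,7R,9aS,9bR)-6,6,9a-trimethyl-2,4,5,5a,6,7,8,9,9a,9b-decahydro-1H-cyclopenta[a]naphthalen-7-ol
Conditions: NaBH4, MeOH/CH2Cl2, 0 °C
Reagents that add atoms: none
Why: Borohydride reduction of a 4,4-dimethyl-3-ketone in a trans-decalin, where hydride is delivered axially on the face opposite to the axial methyl groups on C4 and C10 and should give the equatorial alcohol (3R).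

**Step 15**
Reactants: 19 (5aS,7R,9aS,9bR)-6,6,9a-trimethyl-2,4,5,5a,6,7,8,9,9a,9b-decahydro-1H-cyclopenta[a]naphthalen-7-ol
Product: 20 triethyl{[(5aS,7R,9aS,9bR)-6,6,9a-trimethyl-2,4,5,5a,6,7,8,9,9a,9b-decahydro-1H-cyclopenta[a]naphthalen-7-yl]oxy}silane
Conditions: TESOTf, 2,6-lutidine, CH2Cl2, 0 °C
Reagents that add atoms: triethylsilyl triflate, CC[Si](CC)(CC)OS(=O)(=O)C(F)(F)F
Why: Silylation of a hindered secondary alcohol with the silyl triflate, the triethylsilyl group being stable to the basic steps ahead yet removable at the end without base.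

**Step 16**
Reactants: 20 triethyl{[(5aS,7R,9aS,9bR)-6,6,9a-trimethyl-2,4,5,5a,6,7,8,9,9a,9b-decahydro-1H-cyclopenta[a]naphthalen-7-yl]oxy}silane
Product: 22 3-[(1S,4aS,6R,8aR)-5,5,8a-trimethyl-2-oxo-6-(triethylsilyloxy)decahydronaphthalen-1-yl]propanal, via secondary ozonide 21 (not isolated)
Conditions: O3, CH2Cl2, −78 °C; PPh3, −78 °C to rt
Reagents that add atoms: ozone, [O-][O+]=O
Why: Ozonolysis with reductive work-up of the only C=C bond left opens the auxiliary ring to the C8 ketone and the C13 aldehyde, and C9, now α to the ketone, already carries its chain in the favoured equatorial position.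

**Step 17**
Reactants: 22 3-[(1S,4aS,6R,8aR)-5,5,8a-trimethyl-2-oxo-6-(triethylsilyloxy)decahydronaphthalen-1-yl]propanal
Product: 23 (1S,4aS,6R,8aR)-1-(but-3-yn-1-yl)-5,5,8a-trimethyl-6-(triethylsilyloxy)octahydronaphthalen-2(1H)-one
Conditions: dimethyl (1-diazo-2-oxopropyl)phosphonate, K2CO3, MeOH, 0 °C to rt
Reagents that add atoms: dimethyl (1-diazo-2-oxopropyl)phosphonate, COP(=O)(OC)C(=[N+]=[N-])C(C)=O
Why: Seyferth–Gilbert homologation in the Ohira–Bestmann variant turns the aldehyde into the terminal alkyne (C14 added), while the hindered C8 ketone does not react with the diazophosphonate anion at this temperature.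

**Step 18**
Reactants: 23 (1S,4aS,6R,8aR)-1-(but-3-yn-1-yl)-5,5,8a-trimethyl-6-(triethylsilyloxy)octahydronaphthalen-2(1H)-one
Product: 24 {[(2R,4aS,5R,8aS)-5-(but-3-yn-1-yl)-1,1,4a-trimethyl-6-methylidenedecahydronaphthalen-2-yl]oxy}triethylsilane
Conditions: Ph3PCH3Br, KOt-Bu, THF, 0 °C to reflux
Reagents that add atoms: methyltriphenylphosphonium bromide, C[P+](c1ccccc1)(c1ccccc1)c1ccccc1.[Br-]
Why: Wittig methylenation (C17 added), well tried on 9-substituted 8-oxodecalins of the labdane type, in which enolization can only return the equatorial C9 epimer.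

**Step 19**
Reactants: 24 {[(2R,4aS,5R,8aS)-5-(but-3-yn-1-yl)-1,1,4a-trimethyl-6-methylidenedecahydronaphthalen-2-yl]oxy}triethylsilane
Product: 26 methyl 5-[(1R,4aS,6R,8aS)-5,5,8a-trimethyl-2-methylidene-6-(triethylsilyloxy)decahydronaphthalen-1-yl]pent-2-ynoate, via lithium acetylide 25 (not isolated)
Conditions: n-BuLi, THF, −78 °C; ClCO2Me, −78 to −20 °C
Reagents that add atoms: methyl chloroformate, COC(=O)Cl; n-butyllithium, [Li]CCCC (its lithium stays in 25 only)
Why: Deprotonation of the terminal alkyne and C-acylation of the lithium acetylide with a chloroformate (C15 and the methoxy group added).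

**Step 20**
Reactants: 26 methyl 5-[(1R,4aS,6R,8aS)-5,5,8a-trimethyl-2-methylidene-6-(triethylsilyloxy)decahydronaphthalen-1-yl]pent-2-ynoate
Product: 28 methyl (2Z)-3-methyl-5-[(1R,4aS,6R,8aS)-5,5,8a-trimethyl-2-methylidene-6-(triethylsilyloxy)decahydronaphthalen-1-yl]pent-2-enoate, via alkenylcuprate 27 (not isolated)
Conditions: Me2CuLi (from CuI, MeLi), Et2O/THF, −78 °C; aq NH4Cl at −78 °C
Reagents that add atoms: methyllithium, [Li]C; CuI, [Cu]I (copper stays in 27 only)
Why: Syn carbocupration of a 2-ynoate by a lithium dialkylcuprate, protonated at −78 °C before the alkenylcopper can isomerize through the allenolate, so that C16 and H14 end up cis and C12 cis to the ester (13Z).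

**Step 21**
Reactants: 28 methyl (2Z)-3-methyl-5-[(1R,4aS,6R,8aS)-5,5,8a-trimethyl-2-methylidene-6-(triethylsilyloxy)decahydronaphthalen-1-yl]pent-2-enoate
Product: 30 methyl (2Z)-5-[(1R,2R,4aS,6R,8aS)-2-(hydroxymethyl)-5,5,8a-trimethyl-6-(triethylsilyloxy)decahydronaphthalen-1-yl]-3-methylpent-2-enoate, via B-alkyl-9-BBN 29 (not isolated)
Conditions: 9-BBN, THF, 0 °C to rt; NaBO3·4H2O, THF/H2O, rt
Reagents that add atoms: NaBO3 (as tetrahydrate), [Na+].[O-]OB=O; 9-BBN, B1C2CCCC1CCC2 (stays in 29 only)
Why: Hydroboration–oxidation, in which 9-BBN picks the electron-rich 1,1-disubstituted C8=C17 bond over the electron-poor trisubstituted enoate and adds from the face opposite to the axial C10 methyl group, so that H8 enters there and C17 becomes axial and cis to C20 (8R).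

**Step 22**
Reactants: 30 methyl (2Z)-5-[(1R,2R,4aS,6R,8aS)-2-(hydroxymethyl)-5,5,8a-trimethyl-6-(triethylsilyloxy)decahydronaphthalen-1-yl]-3-methylpent-2-enoate
Product: 31 methyl (2Z)-5-[(1R,2R,4aS,6R,8aS)-2-formyl-5,5,8a-trimethyl-6-(triethylsilyloxy)decahydronaphthalen-1-yl]-3-methylpent-2-enoate
Conditions: Dess–Martin periodinane, NaHCO3, CH2Cl2, 0 °C
Reagents that add atoms: none
Why: Dess–Martin oxidation under bicarbonate buffer, chosen as a method without strong acid or base so that the axial, less stable aldehyde should not epimerize at C8.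

**Step 23**
Reactants: 31 methyl (2Z)-5-[(1R,2R,4aS,6R,8aS)-2-formyl-5,5,8a-trimethyl-6-(triethylsilyloxy)decahydronaphthalen-1-yl]-3-methylpent-2-enoate
Product: 32 methyl (2Z)-5-[(1R,2R,4aS,6R,8aS)-2-formyl-6-hydroxy-5,5,8a-trimethyldecahydronaphthalen-1-yl]-3-methylpent-2-enoate (target; labdane numbering 3R,5S,8R,9R,10S,13Z)
Conditions: HF·pyridine, pyridine/THF, 0 °C
Reagents that add atoms: none
Why: Fluoride cleavage of the triethylsilyl ether in a pyridine-buffered, weakly acidic medium that should touch neither the C8 aldehyde centre, the Z-enoate nor the methyl ester.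

**Compound list**
1 | 2-bromo-1,3-dimethylbenzene | Cc1cccc(C)c1Br | starting material
2 | 2-bromo-1,3-dimethyl-4-nitrobenzene | Cc1ccc([N+](=O)[O-])c(C)c1Br | intermediate
3 | 3-bromo-2,4-dimethylaniline | Cc1ccc(N)c(C)c1Br | intermediate
4 | 3-bromo-2,4-dimethylbenzenediazonium hydrogen sulfate | Cc1ccc([N+]#N)c(C)c1Br.OS(=O)(=O)[O-] | intermediate
5 | 3-bromo-2,4-dimethylphenol | Cc1ccc(O)c(C)c1Br | intermediate
6 | (3-bromo-2,4-dimethylphenoxy)tri(propan-2-yl)silane | Cc1ccc(O[Si](C(C)C)(C(C)C)C(C)C)c(C)c1Br | intermediate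
7 | (3-ethenyl-2,4-dimethylphenoxy)tri(propan-2-yl)silane | Cc1ccc(O[Si](C(C)C)(C(C)C)C(C)C)c(C)c1C=C | intermediate
8 | cyclopent-2-en-1-one | O=C1CCC=C1 | starting material
9 | 2-iodocyclopent-2-en-1-one | O=C1CCC=C1I | intermediate
10 | 9-{2-[2,6-dimethyl-3-(triisopropylsilyloxy)phenyl]ethyl}-9-borabicyclo[3.3.1]nonane | Cc1ccc(O[Si](C(C)C)(C(C)C)C(C)C)c(C)c1CCB1C2CCCC1CCC2 | intermediate
11 | 2-{2-[2,6-dimethyl-3-(triisopropylsilyloxy)phenyl]ethyl}cyclopent-2-en-1-one | Cc1ccc(O[Si](C(C)C)(C(C)C)C(C)C)c(C)c1CCC1=CCCC1=O | intermediate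
12 | (±)-2-{2-[2,6-dimethyl-3-(triisopropylsilyloxy)phenyl]ethyl}cyclopent-2-en-1-ol | Cc1ccc(O[Si](C(C)C)(C(C)C)C(C)C)c(C)c1CCC1=CCCC1O | intermediate
13 | (±)-2-{2-[2,6-dimethyl-3-(triisopropylsilyloxy)phenyl]ethyl}cyclopent-2-en-1-yl methyl carbonate | Cc1ccc(O[Si](C(C)C)(C(C)C)C(C)C)c(C)c1CCC1=CCCC1OC(=O)OC | intermediate
14 | (±)-2-[2-(3-hydroxy-2,6-dimethylphenyl)ethyl]cyclopent-2-en-1-yl methyl carbonate (key-step precursor) | Cc1ccc(O)c(C)c1CCC1=CCCC1OC(=O)OC | intermediate
15 | (9aS,9bR)-6,9a-dimethyl-1,2,4,5,9a,9b-hexahydro-7H-cyclopenta[a]naphthalen-7-one (key-step product) | C1=C2CCC3=C(C)C(=O)C=C[C@@]3(C)[C@@H]2CC1 | intermediate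
16 | (9aS,9bR)-6,9a-dimethyl-1,2,4,5,8,9,9a,9b-octahydro-7H-cyclopenta[a]naphthalen-7-one | C1=C2CCC3=C(C)C(=O)CC[C@@]3(C)[C@@H]2CC1 | intermediate
17 | lithium C3–C4 enolate of the 5S-reduced enone (configuration as in 18) | C1=C2CC[C@@H]3C(C)=C(O[Li])CC[C@@]3(C)[C@@H]2CC1 | intermediate
18 | (5aS,9aS,9bR)-6,6,9a-trimethyl-1,2,4,5,5a,6,8,9,9a,9b-decahydro-7H-cyclopenta[a]naphthalen-7-one | C1=C2CC[C@@H]3C(C)(C)C(=O)CC[C@@]3(C)[C@@H]2CC1 | intermediate
19 | (5aS,7R,9aS,9bR)-6,6,9a-trimethyl-2,4,5,5a,6,7,8,9,9a,9b-decahydro-1H-cyclopenta[a]naphthalen-7-ol | C1=C2CC[C@@H]3C(C)(C)[C@H](O)CC[C@@]3(C)[C@@H]2CC1 | intermediate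
20 | triethylsilyl ether of 19 | C1=C2CC[C@@H]3C(C)(C)[C@H](O[Si](CC)(CC)CC)CC[C@@]3(C)[C@@H]2CC1 | intermediate
21 | secondary ozonide of 20 (1,2,4-trioxolane bridging C8 and C13) | C14OOC2(O4)CC[C@@H]3C(C)(C)[C@H](O[Si](CC)(CC)CC)CC[C@@]3(C)[C@@H]2CC1 | intermediate
22 | 3-[(1S,4aS,6R,8aR)-5,5,8a-trimethyl-2-oxo-6-(triethylsilyloxy)decahydronaphthalen-1-yl]propanal | O=CCC[C@@H]1C(=O)CC[C@@H]2C(C)(C)[C@H](O[Si](CC)(CC)CC)CC[C@@]12C | intermediate
23 | (1S,4aS,6R,8aR)-1-(but-3-yn-1-yl)-5,5,8a-trimethyl-6-(triethylsilyloxy)octahydronaphthalen-2(1H)-one | C#CCC[C@@H]1C(=O)CC[C@@H]2C(C)(C)[C@H](O[Si](CC)(CC)CC)CC[C@@]12C | intermediate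
24 | {[(2R,4aS,5R,8aS)-5-(but-3-yn-1-yl)-1,1,4a-trimethyl-6-methylidenedecahydronaphthalen-2-yl]oxy}triethylsilane | C#CCC[C@@H]1C(=C)CC[C@@H]2C(C)(C)[C@H](O[Si](CC)(CC)CC)CC[C@@]12C | intermediate
25 | lithium acetylide of 24 | [Li]C#CCC[C@@H]1C(=C)CC[C@@H]2C(C)(C)[C@H](O[Si](CC)(CC)CC)CC[C@@]12C | intermediate
26 | methyl 5-[(1R,4aS,6R,8aS)-5,5,8a-trimethyl-2-methylidene-6-(triethylsilyloxy)decahydronaphthalen-1-yl]pent-2-ynoate | COC(=O)C#CCC[C@@H]1C(=C)CC[C@@H]2C(C)(C)[C@H](O[Si](CC)(CC)CC)CC[C@@]12C | intermediate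
27 | lithium methyl(alkenyl)cuprate from 26 (Cu on C14, cis to the new C16 methyl group) | [Li+].COC(=O)/C([Cu-]C)=C(/C)CC[C@@H]1C(=C)CC[C@@H]2C(C)(C)[C@H](O[Si](CC)(CC)CC)CC[C@@]12C | intermediate
28 | methyl (2Z)-3-methyl-5-[(1R,4aS,6R,8aS)-5,5,8a-trimethyl-2-methylidene-6-(triethylsilyloxy)decahydronaphthalen-1-yl]pent-2-enoate | COC(=O)/C=C(/C)CC[C@@H]1C(=C)CC[C@@H]2C(C)(C)[C@H](O[Si](CC)(CC)CC)CC[C@@]12C | intermediate
29 | B-(C17)-alkyl-9-BBN from 28 (8R) | COC(=O)/C=C(/C)CC[C@@H]1[C@H](CB3C4CCCC3CCC4)CC[C@@H]2C(C)(C)[C@H](O[Si](CC)(CC)CC)CC[C@@]12C | intermediate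
30 | methyl (2Z)-5-[(1R,2R,4aS,6R,8aS)-2-(hydroxymethyl)-5,5,8a-trimethyl-6-(triethylsilyloxy)decahydronaphthalen-1-yl]-3-methylpent-2-enoate | COC(=O)/C=C(/C)CC[C@@H]1[C@H](CO)CC[C@@H]2C(C)(C)[C@H](O[Si](CC)(CC)CC)CC[C@@]12C | intermediate
31 | methyl (2Z)-5-[(1R,2R,4aS,6R,8aS)-2-formyl-5,5,8a-trimethyl-6-(triethylsilyloxy)decahydronaphthalen-1-yl]-3-methylpent-2-enoate | COC(=O)/C=C(/C)CC[C@@H]1[C@H](C=O)CC[C@@H]2C(C)(C)[C@H](O[Si](CC)(CC)CC)CC[C@@]12C | intermediate
32 | methyl (2Z)-5-[(1R,2R,4aS,6R,8aS)-2-formyl-6-hydroxy-5,5,8a-trimethyldecahydronaphthalen-1-yl]-3-methylpent-2-enoate | COC(=O)/C=C(/C)CC[C@@H]1[C@H](C=O)CC[C@@H]2C(C)(C)[C@H](O)CC[C@@]12C | target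

**Total step count:** 23. **Longest linear sequence:** 22 (steps 1–5 and 7–23; step 6 is the side branch).

**Steps most likely to fail**

**1. Step 11 (Proposed new method).**
- What may go wrong: closure through the ortho carbon C4, β-hydride elimination of the π-allyl complex to a cyclopentadiene before the hindered C–C bond forms, or weak discrimination of the two allyl termini by the ligand.
- Fallback (known chemistry, no metal) sets out from 12 and comes back at 15.
- Alcohol 12 is converted with MsCl, Et3N and LiCl into the racemic allylic chloride F1.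
- TBAF/AcOH removes the silyl group to give the chlorophenol F2.
- KOt-Bu in t-BuOH/THF under dilution closes ring B by intramolecular C-alkylation of the potassium phenolate (classical alkylative dearomatization). Direct and allylic displacement lead to the same skeleton, and the chair argument for C9/C10 still holds. This gives the racemic dienone F3.
- The enantiomers of F3 are separated by preparative chromatography on a chiral stationary phase; the (9aS,9bR) enantiomer is 15.

**2. Step 21.**
- What may go wrong: slow hydroboration of the hindered C8=C17 bond, which lets the enoate or the ester be attacked, or poor facial selectivity at C8.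
- Fallback sets out from 23 and comes back at 31.
- Ketone 23 undergoes a Wittig reaction with the ylide from (methoxymethyl)triphenylphosphonium chloride and KOt-Bu to give the methyl enol ether F4.
- Carboxylation as in step 19 gives the enol ether ynoate F5, and cuprate addition as in step 20 gives the enol ether Z-enoate F6. Enol ethers tolerate both reagents.
- Hydrolysis with oxalic acid on wet silica gel in CH2Cl2 at 0 °C protonates C8 kinetically on the face opposite to the C10 methyl group. This should release the axial aldehyde 31 without any borane.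

**3. Step 17.**
- What may go wrong: in basic methanol the 1,5-keto aldehyde may close to a bridged aldol (C7 enolate on C13) faster than the aldehyde is homologated.
- Fallback sets out from 22 and comes back at 26.
- A Corey–Fuchs olefination (CBr4, PPh3, Et3N, CH2Cl2, 0 °C; neutral, aldehyde-selective) gives the dibromoalkene ketone F7.
- Wittig methylenation as in step 18 gives the dibromoalkene with the 8(17)-methylidene group F8.
- n-BuLi (2.2 equiv, THF, −78 °C) turns F8 into acetylide 25, which is trapped in the same flask with ClCO2Me to give 26.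

**Further compounds**
F1 | step 11 | racemic allylic chloride, {3-[2-(5-chlorocyclopent-1-en-1-yl)ethyl]-2,4-dimethylphenoxy}tri(propan-2-yl)silane | Cc1ccc(O[Si](C(C)C)(C(C)C)C(C)C)c(C)c1CCC1=CCCC1Cl
F2 | step 11 | chlorophenol, (±)-3-[2-(5-chlorocyclopent-1-en-1-yl)ethyl]-2,4-dimethylphenol | Cc1ccc(O)c(C)c1CCC1=CCCC1Cl
F3 | step 11 | racemic dienone, (9aS*,9bR*)-6,9a-dimethyl-1,2,4,5,9a,9b-hexahydro-7H-cyclopenta[a]naphthalen-7-one | C1=C2CCC3=C(C)C(=O)C=C[C@@]3(C)[C@@H]2CC1.C1=C2CCC3=C(C)C(=O)C=C[C@]3(C)[C@H]2CC1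
F4 | step 21 | methyl enol ether, 8-(methoxymethylidene) analogue of 24 (E/Z mixture) | C#CCC[C@@H]1C(=COC)CC[C@@H]2C(C)(C)[C@H](O[Si](CC)(CC)CC)CC[C@@]12C
F5 | step 21 | enol ether ynoate, 8-(methoxymethylidene) analogue of 26 | COC(=O)C#CCC[C@@H]1C(=COC)CC[C@@H]2C(C)(C)[C@H](O[Si](CC)(CC)CC)CC[C@@]12C
F6 | step 21 | enol ether Z-enoate, 8-(methoxymethylidene) analogue of 28 | COC(=O)/C=C(/C)CC[C@@H]1C(=COC)CC[C@@H]2C(C)(C)[C@H](O[Si](CC)(CC)CC)CC[C@@]12C
F7 | step 17 | dibromoalkene ketone, (1S,4aS,6R,8aR)-1-(4,4-dibromobut-3-en-1-yl)-5,5,8a-trimethyl-6-(triethylsilyloxy)octahydronaphthalen-2(1H)-one | BrC(Br)=CCC[C@@H]1C(=O)CC[C@@H]2C(C)(C)[C@H](O[Si](CC)(CC)CC)CC[C@@]12C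
F8 | step 17 | dibromoalkene with the 8(17)-methylidene group | BrC(Br)=CCC[C@@H]1C(=C)CC[C@@H]2C(C)(C)[C@H](O[Si](CC)(CC)CC)CC[C@@]12C
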